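## Structural features

The target is a linear tridepside with no fused rings. Three 6-methyl-2,4-dioxygenated benzoyl units (rings A, B and C) are joined head to tail by two aryl ester bonds: the carboxyl carbon of ring B is bound to O-4 of ring A, and the carboxyl carbon of ring C to O-4 of ring B. Ring A ends in a methyl ester and keeps a free 2-OH chelated to it, ring B carries a 2-OMe, and ring C carries free 2-OH and 4-OH. There is no stereocentre and no axis that must be controlled, so the problem is one of regio- and chemoselectivity only. The fragile groups are the two depside esters (activated aryl esters, open to hydrolysis, aminolysis and transesterification), the oxidisable phenols, and the electron-rich 2,4-dioxygenated benzoic acids met on the way, which decarboxylate in warm acid. The real difficulty is that three almost identical rings must carry five oxygens in three different states (OH, OMe, O-acyl), that every acyl carbon is flanked by two ortho substituents, and that ring C with two free hydroxyls would normally need both masked for the acylation and unmasked afterwards without harm to the depside esters. The key step exploits the position of the ring C 4-OH: C4 of ring C lies between C3–H and C5–H, so if that oxygen is left out, C4–H is the only aromatic C–H of the whole tridepside with no ortho substituent. In rings A and B, C3–H and C5–H are each flanked on both sides, and in ring C, C3–H and C5–H are flanked on one side. That C–H can therefore be singled out by a sterically governed borylation and turned into the hydroxyl last, and ring C can be brought in as a salicylic acid with a single protecting group.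

All structures in the plan were checked atom by atom against the target and against one another; the ring numbering, the substitution pattern of each ring and the step count to the precursor are consistent, so none needed correction.

## Logic of the disconnections

**16 ⇒ 15.** The acetyl C–O bond on O-2 of ring C is cut. An acetate is the one phenol protecting group that has no aromatic C–H of its own and does not direct the iridium catalyst, so it is the right spectator for the step before. The demand on the forward step is chemoselectivity: an unhindered aryl acetate must be cleaved while two di-ortho-substituted aryl benzoate esters and a methyl ester stay intact.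

**15 ⇒ 11 + 12.** The C4–O bond of ring C is cut, and the hydroxyl is traced back to a C–H bond, with 12 as the boron source. This is the strategic cut: ring C then derives from a mono-hydroxy acid that needs one protecting group instead of two. The forward step must choose one of seven aromatic C–H bonds, tolerate three esters, an aryl acetate and a free phenol, and deliver oxygen without over-oxidising the product.

**11 ⇒ 7 + 9 (through 10).** The acyl carbon–O bond of the B–C ester is cut, which is the most convergent cut and gives two pieces of similar size. The forward acylation must take place at the unchelated 4-OH of ring B and not at the chelated 2-OH of ring A, with a di-ortho-substituted acyl donor and without acetyl transfer from the neighbouring acetate.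

**9 ⇒ 8.** The acetyl C–O bond is cut, leading back to a purchasable salicylic acid. The forward step is a simple O-acetylation of a chelated phenol in the presence of the free acid.

**7 ⇒ 6.** The O–CH2 bond of a benzyl ether on O-4 of ring B is cut. The benzyl group has to leave before the C–H functionalisation, because its phenyl ring would offer unhindered C–H bonds to the catalyst. The forward hydrogenolysis must spare the depside ester, which it should.

**6 ⇒ 4 + 1 (through 5).** The acyl carbon–O bond of the A–B ester is cut. Ring A is used as 1 without any protection, which saves two steps. The forward step must acylate the free 4-OH of 1 in preference to its chelated 2-OH and must activate a hindered, electron-rich acid without decarboxylating it.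

**4 ⇒ 3 ⇒ 2 ⇒ 1.** The ester O–CH3 bond (by hydrolysis), then the O–CH3 bond of the 2-methoxy group, then the O–CH2Ph bond are cut in turn. Rings A and B thus come from the same purchasable compound 1. The forward order (benzylation of the unchelated 4-OH first, methylation of the chelated 2-OH second, forcing saponification last) rests on the difference in acidity and chelation of the two hydroxyls.

## Other disconnections considered

**Alternative 1:** The cut is through C1–C2 and C5–C6 of ring B, so ring B is built de novo. The forward key step is a Diels–Alder reaction of the ring A aryl but-2-ynoate A1, methyl 2-(benzyloxy)-4-(but-2-ynoyloxy)-6-methylbenzoate, with the ketene acetal diene A2, 1,1-dimethoxy-3-(trimethylsilyloxy)buta-1,3-diene. The nucleophilic terminal CH2 of A2 should bond to the methyl-bearing alkyne carbon and the acetal carbon to the ester-bearing one. Loss of one methoxy group as the alcohol and of the silyl group would then aromatise the adduct to A3, the ring A O-benzyl ether of the A–B phenol.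

- In its favour: ring B would arrive with 2-OMe and 4-OH already differentiated, and the A–B ester is made as an unhindered ynoate ester before the ring exists. The hindered esterification and the benzylation, methylation and saponification of the ring B acid are avoided.
- Against it: A2 is moisture-sensitive and must be prepared (about two steps from a β-keto ester). A1 is an activated aryl ester, so the electron-rich diene may add in Mukaiyama–Michael or acyl-substitution fashion without cyclising, and a β-methyl ynoate is a sluggish dienophile. Ring A O-2 must be benzylated, which needs prior differentiation of O-2 and O-4 (three to four steps to A1). The ring C problem is untouched: A3 would still have to be acylated with a doubly protected acid such as A4, 2,4-bis(benzyloxy)-6-methylbenzoic acid (two steps from 1), and three benzyl groups removed.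
- Comparison: structurally both plans pass through the same A–B framework, A3 being the benzyl ether of 7. Regiocontrol would be electronic here and steric in the chosen plan, and both are predictable. The count would be about ten operations with a longest line of about six, against nine and eight. The alternative is the better plan in convergence, about equal in total count, and its final hydrogenolysis is chemoselectively safer than the acetate removal of step 9. The chosen plan is better in using only stable purchasable building blocks and one protecting group on ring C.

**Alternative 2:** The cut is the O–C4 bond of ring B inside the B–C ester, an aryl C–O bond instead of an acyl C–O bond. The forward key step would couple the ring B arylboronic acid A5 with acid A4 under Cu(OTf)2 (divalent copper), a weak amine base and air. Transmetalation of the aryl group to copper, binding of the carboxylate, oxidation to trivalent copper and C–O reductive elimination would give A6, the ring C di-O-benzyl ether of the target (a Chan–Lam-type esterification).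

- In its favour: the di-ortho-substituted, electron-rich ring C acid reacts as a carboxylate nucleophile and is never activated as an acyl electrophile. Steric hindrance at the carbonyl, acylium chemistry and decarboxylation are sidestepped under mild conditions.
- Against it: A5 would have to be made from 7 by O-triflation and Miyaura borylation. A phenol oxygen that is already in place would be exchanged for boron only to remake a C–O bond at the same carbon. The free ring A phenol of A5 is itself a Chan–Lam nucleophile (diaryl ether formation, oligomerisation). Protodeboronation and oxidative hydroxylation back to 7 may compete. Copper is used in stoichiometric amount, and ring C still needs two benzyl groups.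
- Comparison: structurally all ring C oxygens come from the orsellinate pool, so there is no question where the 4-oxygen ends up, and the final hydrogenolysis touches no ester. On these two points the alternative is the equal or the better of the chosen plan. Mechanistically both make an aryl C–O bond by way of an arylboron compound, but here at a pre-functionalised carbon with stoichiometric copper, and in the chosen plan at a C–H bond with catalytic iridium. In step economy it would need about eleven steps with a longest line of nine, against nine and eight, so the chosen plan is shorter.

**Alternative 3:** The cut is the acyl carbon–O4 bond of the B–C ester, the same bond the chosen plan makes in step 7, but with ring C fully oxygenated. The forward key step would irradiate the benzodioxinone A7, 7-(benzyloxy)-2,2,5-trimethyl-4H-benzo[d][1,3]dioxin-4-one, near 300 nm. Cycloreversion with loss of the ketal carbonyl fragment would give the quinoketene A8, 3-(benzyloxy)-5-methyl-6-(oxomethylidene)cyclohexa-2,4-dien-1-one. The 4-OH of ring B of 7 would add to it and give A9, the ring C 4-O-benzyl ether of the target, with the ring C 2-OH set free in the same event.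

- In its favour: one group masks both the acid and the 2-OH. The electrophile is an unhindered sp carbon, so the di-ortho problem of the acyl transfer disappears. The conditions are neutral, no coupling reagent is needed, and only a benzyl ether remains to be removed.
- Against it: A7 would take about three steps from 1 (saponification to an acid that decarboxylates easily, acetonide formation, 7-O-benzylation). Compound 7 and the product A9 carry salicylate and aryl benzoate chromophores that absorb in the same region, so inner-filter effects and photo-Fries rearrangement of the depside esters may compete. A8 may also be captured by water or by the chelated ring A phenol, or dimerise.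
- Comparison: structurally both plans make the same B–C ester from 7. The alternative brings the ring C 4-oxygen in from the start and so carries none of the risk of a late C–H oxidation, and its end game (hydrogenolysis) is safer than step 9; on both points it is the better plan. Mechanistically it replaces a thermal acyl chloride acylation by a photochemical retro-[4+2] and ketene capture. In step economy it would be about ten steps with a longest line of seven, against nine and eight, which is roughly equal. The chosen plan is better in avoiding photochemistry on a strongly absorbing substrate and in needing no protecting group for the ring C 4-oxygen.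

Key step: step 8

Assumption: 1, 8 and 12 are purchased, and Oxone means the commercial triple salt 2KHSO5·KHSO4·K2SO4, whose active component is KHSO5.

## Route

Step 1
Reactants: 1 methyl orsellinate (methyl 2,4-dihydroxy-6-methylbenzoate)
Product: 2 methyl 4-(benzyloxy)-2-hydroxy-6-methylbenzoate
Conditions: BnBr (1.05 equiv), K2CO3, acetone, reflux
Reagents that add atoms: benzyl bromide, BrCc1ccccc1
Why: Williamson ether synthesis; the 4-OH is the more acidic, unchelated hydroxyl while the 2-OH is hydrogen-bonded to the ester carbonyl, so one equivalent of benzyl bromide should alkylate O-4 only.

Step 2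
Reactants: 2 methyl 4-(benzyloxy)-2-hydroxy-6-methylbenzoate
Product: 3 methyl 4-(benzyloxy)-2-methoxy-6-methylbenzoate
Conditions: MeI, K2CO3, DMF, 50 °C
Reagents that add atoms: iodomethane, CI
Why: Williamson O-methylation of the remaining chelated phenol under more forcing conditions (polar aprotic solvent, excess of a small electrophile).

Step 3
Reactants: 3 methyl 4-(benzyloxy)-2-methoxy-6-methylbenzoate
Product: 4 4-(benzyloxy)-2-methoxy-6-methylbenzoic acid
Conditions: KOH, DMSO/H2O, 90 °C; then cold 1 M HCl
Reagents that add atoms: potassium hydroxide, [K+].[OH-] (its oxygen becomes the carboxyl OH)
Why: Saponification of a di-ortho-substituted methyl benzoate, which needs poorly solvated hydroxide at elevated temperature; the benzyl and methyl ethers are inert, and cold acidification avoids decarboxylation of the electron-rich acid.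

Step 4
Reactants: 4 4-(benzyloxy)-2-methoxy-6-methylbenzoic acid; 1 methyl orsellinate
Product: 6 methyl 4-{[4-(benzyloxy)-2-methoxy-6-methylbenzoyl]oxy}-2-hydroxy-6-methylbenzoate (A–B benzyl ether), via mixed trifluoroacetic anhydride 5 (not isolated)
Conditions: TFAA, toluene, 0 °C → rt
Reagents that add atoms: trifluoroacetic anhydride, O=C(OC(=O)C(F)(F)F)C(F)(F)F (trifluoroacetyl group of the intermediate 5 only)
Why: Mixed-anhydride depside esterification; the electron-rich acid is activated as 5, whose acylium character overcomes the two ortho substituents, and the free 4-OH of 1 should be acylated in preference to the chelated, flanked 2-OH.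

Step 5
Reactants: 6 A–B benzyl ether
Product: 7 methyl 2-hydroxy-4-[(4-hydroxy-2-methoxy-6-methylbenzoyl)oxy]-6-methylbenzoate (A–B phenol)
Conditions: H2 (1 atm), 10% Pd/C, EtOAc, rt
Reagents that add atoms: none
Why: Catalytic hydrogenolysis of the benzyl aryl ether on palladium on carbon; aryl and methyl esters are not reduced, and the benzyl group is removed here because its phenyl ring would compete in step 8.

Step 6
Reactants: 8 6-methylsalicylic acid (2-hydroxy-6-methylbenzoic acid)
Product: 9 2-acetoxy-6-methylbenzoic acid
Conditions: Ac2O, cat. H2SO4, 55 °C; then H2O
Reagents that add atoms: acetic anhydride, CC(=O)OC(C)=O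
Why: Acid-catalysed O-acetylation of a salicylic acid (the aspirin reaction); any mixed carboxylic anhydride is hydrolysed in the aqueous work-up.

Step 7
Reactants: 9 2-acetoxy-6-methylbenzoic acid; 7 A–B phenol
Product: 11 methyl 4-({4-[(2-acetoxy-6-methylbenzoyl)oxy]-2-methoxy-6-methylbenzoyl}oxy)-2-hydroxy-6-methylbenzoate (4-deoxy tridepside with ring C 2-O-acetate), via 2-acetoxy-6-methylbenzoyl chloride 10 (not isolated)
Conditions: (COCl)2, cat. DMF, CH2Cl2, 0 °C → rt, evaporate; then 7, Et3N, CH2Cl2, 0 °C → rt
Reagents that add atoms: oxalyl chloride, O=C(Cl)C(=O)Cl (chlorine of the intermediate 10 only)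
Why: Acid chloride formation under Vilsmeier-type catalysis, then base-mediated acylation of a phenol; the unchelated, more acidic 4-OH of ring B should react while the chelated 2-OH of ring A stays free, and no nucleophilic acyl-transfer catalyst is used so that the acetate is not shuffled.

Step 8
Reactants: 11 4-deoxy tridepside with ring C 2-O-acetate; 12 bis(pinacolato)diboron
Product: 15 methyl 4-({4-[(2-acetoxy-4-hydroxy-6-methylbenzoyl)oxy]-2-methoxy-6-methylbenzoyl}oxy)-2-hydroxy-6-methylbenzoate (ring C 2-O-acetate of the target), via ring A O-Bpin borate 13 (not isolated), via ring C 4-Bpin arylboronate 14 (not isolated)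
Conditions: HBpin (1.2 equiv), [Ir(OMe)(cod)]2 (2 mol%), dtbpy (4 mol%), THF, rt → 50 °C; then B2pin2 (1.0 equiv), 80 °C; then acetone, aq. Oxone (2KHSO5·KHSO4·K2SO4), 0 °C → rt, 15 min; aq. NaHSO3
Reagents that add atoms: potassium peroxymonosulfate (KHSO5, active salt of Oxone), [K+].[O-]S(=O)(=O)OO (oxygen of the new ring C hydroxyl); pinacolborane, CC1(C)OBOC1(C)C (Bpin on the ring A oxygen of the intermediates 13 and 14 only)
Why: Sterically controlled iridium-catalysed aromatic C–H borylation followed by peroxymonosulfate oxidation of the arylboronate in the same flask, the closest known reaction type being the one-pot meta C–H borylation–oxidation of 1,3-di- and 1,2,3-trisubstituted arenes to phenols. The precatalyst, dtbpy (4,4'-di-tert-butyl-2,2'-bipyridine) and the boron reagents give a trivalent iridium tris(boryl) complex, which cleaves an aromatic C–H bond and releases aryl–Bpin by C–B reductive elimination, after which 12 restores the tris(boryl) and sets HBpin free. The ring A phenol is first capped by HBpin as the borate 13 with loss of H2, so no acidic O–H meets the iridium boryls. Site selectivity is the only selectivity needed and it is steric: of the seven aromatic C–H bonds of 13, the two of ring A and the two of ring B are each flanked by two substituents and C3–H and C5–H of ring C by one, so only C4–H of ring C, meta to both the acetate and the methyl group, has two hydrogen neighbours. In 14 the HSO5– anion adds to boron and the aryl group migrates from boron to oxygen with loss of sulfate, so the hydroxyl arrives exactly at C4, and the aqueous medium hydrolyses both borate esters and returns the ring A phenol. The aryl esters, the aryl acetate and the methyl ether are inert to both stages, and the oxidation is kept short and cold so that the new phenol is not oxidised further. No ring is closed and no stereocentre is formed.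

Step 9
Reactants: 15 ring C 2-O-acetate of the target
Product: 16 methyl 4-({4-[(2,4-dihydroxy-6-methylbenzoyl)oxy]-2-methoxy-6-methylbenzoyl}oxy)-2-hydroxy-6-methylbenzoate (target)
Conditions: NH4OAc, MeOH/H2O (4:1), rt
Reagents that add atoms: none
Why: Chemoselective solvolysis of a phenolic acetate under nearly neutral conditions; the acetyl carbonyl is unhindered, whereas both depside carbonyls are shielded by two ortho substituents against addition, so only the acetate should be cleaved.

## Compound list

1 | methyl orsellinate (methyl 2,4-dihydroxy-6-methylbenzoate) | COC(=O)c1c(C)cc(O)cc1O | starting material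
2 | methyl 4-(benzyloxy)-2-hydroxy-6-methylbenzoate | COC(=O)c1c(C)cc(OCc2ccccc2)cc1O | intermediate
3 | methyl 4-(benzyloxy)-2-methoxy-6-methylbenzoate | COC(=O)c1c(C)cc(OCc2ccccc2)cc1OC | intermediate
4 | 4-(benzyloxy)-2-methoxy-6-methylbenzoic acid | COc1cc(OCc2ccccc2)cc(C)c1C(=O)O | intermediate
5 | 4-(benzyloxy)-2-methoxy-6-methylbenzoic trifluoroacetic anhydride | COc1cc(OCc2ccccc2)cc(C)c1C(=O)OC(=O)C(F)(F)F | intermediate (not isolated)
6 | methyl 4-{[4-(benzyloxy)-2-methoxy-6-methylbenzoyl]oxy}-2-hydroxy-6-methylbenzoate | COC(=O)c1c(C)cc(OC(=O)c2c(C)cc(OCc3ccccc3)cc2OC)cc1O | intermediate
7 | methyl 2-hydroxy-4-[(4-hydroxy-2-methoxy-6-methylbenzoyl)oxy]-6-methylbenzoate | COC(=O)c1c(C)cc(OC(=O)c2c(C)cc(O)cc2OC)cc1O | intermediate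
8 | 6-methylsalicylic acid | Cc1cccc(O)c1C(=O)O | starting material
9 | 2-acetoxy-6-methylbenzoic acid | CC(=O)Oc1cccc(C)c1C(=O)O | intermediate
10 | 2-acetoxy-6-methylbenzoyl chloride | CC(=O)Oc1cccc(C)c1C(=O)Cl | intermediate (not isolated)
11 | methyl 4-({4-[(2-acetoxy-6-methylbenzoyl)oxy]-2-methoxy-6-methylbenzoyl}oxy)-2-hydroxy-6-methylbenzoate | COC(=O)c1c(C)cc(OC(=O)c2c(C)cc(OC(=O)c3c(C)cccc3OC(C)=O)cc2OC)cc1O | intermediate
12 | bis(pinacolato)diboron | CC1(C)OB(OC1(C)C)B1OC(C)(C)C(C)(C)O1 | starting material
13 | ring A O-Bpin borate of 11 | COC(=O)c1c(C)cc(OC(=O)c2c(C)cc(OC(=O)c3c(C)cccc3OC(C)=O)cc2OC)cc1OB1OC(C)(C)C(C)(C)O1 | intermediate (not isolated)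
14 | ring C 4-Bpin arylboronate of 13 | COC(=O)c1c(C)cc(OC(=O)c2c(C)cc(OC(=O)c3c(C)cc(B4OC(C)(C)C(C)(C)O4)cc3OC(C)=O)cc2OC)cc1OB1OC(C)(C)C(C)(C)O1 | intermediate (not isolated)
15 | methyl 4-({4-[(2-acetoxy-4-hydroxy-6-methylbenzoyl)oxy]-2-methoxy-6-methylbenzoyl}oxy)-2-hydroxy-6-methylbenzoate | COC(=O)c1c(C)cc(OC(=O)c2c(C)cc(OC(=O)c3c(C)cc(O)cc3OC(C)=O)cc2OC)cc1O | intermediate
16 | methyl 4-({4-[(2,4-dihydroxy-6-methylbenzoyl)oxy]-2-methoxy-6-methylbenzoyl}oxy)-2-hydroxy-6-methylbenzoate | COC(=O)c1c(C)cc(OC(=O)c2c(C)cc(OC(=O)c3c(C)cc(O)cc3O)cc2OC)cc1O | target

## Step count and least certain steps

Total step count: 9. Longest linear sequence: 8 steps (steps 1, 2, 3, 4, 5, 7, 8, 9 from 1). The branch from 8 has 4 steps (6, 7, 8, 9).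

**Step 8 (key step).** The borylation may stall because the many carbonyl oxygens, or phenol that escaped O-borylation, bind or protonate the iridium boryl species. Some borylation next to the acetate (C3 of ring C) would erode the site selectivity. In the oxidation stage the new phenol or the electron-rich ring B may be oxidised further by peroxymonosulfate or by the dioxirane it forms with acetone. The fallback takes the ring C 4-oxygen from the orsellinate pool and sets out from 2 and 7. Saponification of 2 (KOH, aq. DMSO, cold acidification) would give 4-(benzyloxy)-2-hydroxy-6-methylbenzoic acid F1, whose chelated 2-OH needs no protection. TFAA in toluene would convert it into its mixed trifluoroacetic anhydride F2 (not isolated), which acylates the ring B 4-OH of 7 to the ring C 4-O-benzyl ether of the target F3 (identical with A9). Hydrogenolysis (H2, Pd/C) then gives 16, where the fallback comes back to the route, and steps 6 to 9 are bypassed.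

**Step 9.** Ammonia or methanol may attack the depside esters as well, above all the B–C ester once the neighbouring ring C phenol is free, or the acetate may be cleaved incompletely under conditions mild enough to spare them. The fallback dispenses with the acyl protecting group and sets out from 8 and 7. TFAA in toluene would turn 8, whose 2-OH is chelated, into 2-hydroxy-6-methylbenzoic trifluoroacetic anhydride F4 (not isolated). This acylates 7 to methyl 2-hydroxy-4-({4-[(2-hydroxy-6-methylbenzoyl)oxy]-2-methoxy-6-methylbenzoyl}oxy)-6-methylbenzoate F5. The conditions of step 8 with 2.4 equiv of HBpin would then cap both phenols and borylate C4–H of ring C to the O,O-bis(Bpin) ring C 4-Bpin intermediate F6 (not isolated), and Oxone and water convert it directly into 16, where the fallback rejoins the route. The price is a borate group next to C3–H of ring C, which may draw some borylation to that position.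

**Step 7.** The ortho acetoxy carbonyl may take part at the hindered acid chloride carbon and form a cyclic acyloxonium species, so that the phenol attacks the acetyl carbon and is acetylated instead of aroylated. Aroylation may also simply be slow, or a second acylation may occur at ring A O-2. The fallback uses an acyl donor that carries no acetyl group and sets out from 8 and 7. Acetone, TFAA and TFA would convert 8 into 2,2,5-trimethyl-4H-benzo[d][1,3]dioxin-4-one F7. Irradiation near 300 nm in the presence of 7 would release the quinoketene 5-methyl-6-(oxomethylidene)cyclohexa-2,4-dien-1-one F8 (not isolated), which the ring B 4-OH captures to give F5. From F5 the path of the step 9 fallback (through F6) leads to 16, where the route is rejoined.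

**Step 4.** Acylation may lose its site selectivity (reaction at the chelated O-2 or at both oxygens), the acylium-like mixed anhydride may C-acylate the resorcinol ring of 1, or 4 may decarboxylate in the acidic medium. The fallback moves from acid-promoted acylium transfer to anionic acylation, where the more acidic 4-OH of 1 is selected by deprotonation, and sets out from 4 and 1. Oxalyl chloride with catalytic DMF would give 4-(benzyloxy)-2-methoxy-6-methylbenzoyl chloride F9, which is added to 1 and one equivalent of K2CO3 in acetone to give 6, where the route continues.

## Further compounds

F1 | step 8 | 4-(benzyloxy)-2-hydroxy-6-methylbenzoic acid | Cc1cc(OCc2ccccc2)cc(O)c1C(=O)O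
F2 | step 8 | 4-(benzyloxy)-2-hydroxy-6-methylbenzoic trifluoroacetic anhydride | Cc1cc(OCc2ccccc2)cc(O)c1C(=O)OC(=O)C(F)(F)F
F3 | step 8 | ring C 4-O-benzyl ether of the target | COC(=O)c1c(C)cc(OC(=O)c2c(C)cc(OC(=O)c3c(C)cc(OCc4ccccc4)cc3O)cc2OC)cc1O
F4 | step 9 | 2-hydroxy-6-methylbenzoic trifluoroacetic anhydride | Cc1cccc(O)c1C(=O)OC(=O)C(F)(F)F
F5 | step 9 | methyl 2-hydroxy-4-({4-[(2-hydroxy-6-methylbenzoyl)oxy]-2-methoxy-6-methylbenzoyl}oxy)-6-methylbenzoate | COC(=O)c1c(C)cc(OC(=O)c2c(C)cc(OC(=O)c3c(C)cccc3O)cc2OC)cc1O
F6 | step 9 | O,O-bis(Bpin) ring C 4-Bpin derivative of F5 | COC(=O)c1c(C)cc(OC(=O)c2c(C)cc(OC(=O)c3c(C)cc(B4OC(C)(C)C(C)(C)O4)cc3OB3OC(C)(C)C(C)(C)O3)cc2OC)cc1OB1OC(C)(C)C(C)(C)O1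
F7 | step 7 | 2,2,5-trimethyl-4H-benzo[d][1,3]dioxin-4-one | Cc1cccc2OC(C)(C)OC(=O)c12
F8 | step 7 | 5-methyl-6-(oxomethylidene)cyclohexa-2,4-dien-1-one | O=C=C1C(=O)C=CC=C1C
F9 | step 4 | 4-(benzyloxy)-2-methoxy-6-methylbenzoyl chloride | COc1cc(OCc2ccccc2)cc(C)c1C(=O)Cl
A1 | alternative 1 | methyl 2-(benzyloxy)-4-(but-2-ynoyloxy)-6-methylbenzoate | COC(=O)c1c(C)cc(OC(=O)C#CC)cc1OCc1ccccc1
A2 | alternative 1 | 1,1-dimethoxy-3-(trimethylsilyloxy)buta-1,3-diene | COC(OC)=CC(=C)O[Si](C)(C)C
A3 | alternative 1 | methyl 2-(benzyloxy)-4-[(4-hydroxy-2-methoxy-6-methylbenzoyl)oxy]-6-methylbenzoate | COC(=O)c1c(C)cc(OC(=O)c2c(C)cc(O)cc2OC)cc1OCc1ccccc1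
A4 | alternative 1 | 2,4-bis(benzyloxy)-6-methylbenzoic acid | Cc1cc(OCc2ccccc2)cc(OCc2ccccc2)c1C(=O)O
A5 | alternative 2 | [4-({3-hydroxy-4-(methoxycarbonyl)-5-methylphenoxy}carbonyl)-3-methoxy-5-methylphenyl]boronic acid | COC(=O)c1c(C)cc(OC(=O)c2c(C)cc(B(O)O)cc2OC)cc1O
A6 | alternative 2 | ring C di-O-benzyl ether of the target | COC(=O)c1c(C)cc(OC(=O)c2c(C)cc(OC(=O)c3c(C)cc(OCc4ccccc4)cc3OCc3ccccc3)cc2OC)cc1O
A7 | alternative 3 | 7-(benzyloxy)-2,2,5-trimethyl-4H-benzo[d][1,3]dioxin-4-one | Cc1cc(OCc2ccccc2)cc2OC(C)(C)OC(=O)c12
A8 | alternative 3 | 3-(benzyloxy)-5-methyl-6-(oxomethylidene)cyclohexa-2,4-dien-1-one | O=C=C1C(=O)C=C(OCc2ccccc2)C=C1C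
A9 | alternative 3 | ring C 4-O-benzyl ether of the target | COC(=O)c1c(C)cc(OC(=O)c2c(C)cc(OC(=O)c3c(C)cc(OCc4ccccc4)cc3O)cc2OC)cc1O
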